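The substrate D takes the reagent X in two steps, first to D.X and then to X.D.X, and D.X is the product I wanted.

    X + D.X → X.D.X (k1 = 0.0337 /M/min)
    D ⇌ L (K2 = 2.28, k2 = 0.00693 /min)
    D + X → D.X (k3 = 0.253 /M/min)
    2 D → D2 (k4 = 0.0532 /M/min)
    X ⇌ E, rate k5*([X] - [E]/K5) per volume of the first phase (K5 = 0.443, k5 = 0.0132 /min)

D 0.22 M; E 0.154 M; time 10 h; volume of the second phase over the first 0.50

- percentages count the D that a species holds: one D2 counts as two
- a step written with two of one species runs at k times the square of its concentration and takes two of it each time
- in the second phase: E; everything else is in the first
- charges count per volume of the first phase; a concentration in a rate is the amount of a species over the volume of its own phase; every rate counts per litre of the first phase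
- run time (flask): 10 h

- amount of D.X at 10 h, in percent of the D charged
- the change that raises the amount of D.X at 10 h, in percent of the D charged most ("none" if none brings more than 2 percentage points) (Thursday's / Sunday's / none)
- amount of D.X at 10 h, in percent of the D charged, after Thursday's

The first line spends D.X with the same X that makes it in the third, so I took the selectivity factor s, the rate constant for making D.X over that for spending it, 7.51. For two equal sites on D, the statistical zero of this scale is 2, and this D stands 3.75 times above it. X cancels from the ratio of those two rates, so in this scheme D.X rises while the balance s[D]/[D.X] is above one and falls while it is below. But the second line shelves D as L, with a forward half-life of 1.7 h, and the fourth turns D into D2, with a first half-life of 0.712 h. The last line needs 0.280 h to deliver the charge of E at its opening rate, which is longer than the 0.21 h half-life of X by the third line at the charged concentrations. The charges of E and D cap D.X at 70.0% of the D charged, by the steps listed with no other path taking anything. I committed to that ceiling and the balance test, not to a yield.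

The forecast gave 32%, none and 23%, holding that the faster transfer “only trims early D2 loss”.

The flask gave 33.7%, best change Sunday's, and 18.9% after Thursday's. Sunday's brought 3.3 percentage points, above the margin of 2 points, so the forecast parted from the flask there. At 10.0 h in this flask the balance read 0.720, below one, and D.X had gone from 34.9% at 5.00 h to 33.7%. The neighbour with 0.055 M of D, all else held, had 2.80 of E charged per D. At the same time its D stood at 0.963% and its D.X at 23.3%, so its balance read 0.311, below one, and its X.D.X held 57.7%.

The rate constants were drawn at random within sensible limits; what happens was integrated by code.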